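**Design of a synthesis of CNP0303865.1 (compound 36)**

Abbreviations: TBS = tert-butyldimethylsilyl, PMB = 4-methoxybenzyl, TES = triethylsilyl, PivCl = pivaloyl chloride, DMPU = N,N'-dimethylpropyleneurea, TFA = trifluoroacetic acid.

## The problem

The target 36 is a germacranolide. Its ten-membered carbocycle (C1–C10, germacrane numbering) is trans-fused at C6/C7 to an α-methylene-γ-butyrolactone (C6–O–C12(=O)–C11(=C13)–C7). It carries a methacrylate on the C8 oxygen, a trisubstituted olefin C3=C4 with C15H2OH on C4 and with C2 and C5 cis within the ring, and C14H2OH on the sp3 carbon C10. There are four stereocentres: 6R, 7R and 8R are contiguous, and 10R is separated from them by C9. C6 can dictate C7 while both sit on a five-membered ring, because a nucleophile enters anti to the resident substituent. C8 lies outside that ring and can take its configuration from C7 only through ring conformation or a reagent, and C10 is too remote to be set by the others and needs its own source of asymmetry. The carbocycle is a strained medium ring, so its closure belongs on a bond whose formation creates no stereocentre. Several groups are fragile: the α-methylene lactone and the methacrylate are Michael acceptors and extra olefins in a metathesis, a C8 ketone next to the exocyclic methylene would let the double bond slide into the lactone ring, and a free C8 alkoxide can translactonise onto C12. The enabling feature is that C7 is the β-carbon of a butenolide, C6–O–C12(=O)–C11=C7, whose faces are distinguished by the C6 substituent. C8 can therefore arrive at C7 as an acyl-anion equivalent trans to the C5 arm, and the C11 enolate can take C13 as an aminomethyl group, a masked methylene, in the same flask.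

## Retrosynthesis

**36 ⇒ 35 ⇒ 33.** Only O–Si bonds and the C11=C13 double bond are touched. The two primary hydroxyls stay silylated to the end (35). The exocyclic methylene is kept as its dimethylamine adduct 33 and is released last by quaternisation and elimination through 34. Unveiling it earlier would expose a Michael acceptor to hydride and, next to a C8 ketone, invite migration of the double bond into the ring. The forward steps need only be mild enough for two enoates.

**33 ⇒ 32 ⇒ 31.** The C8–O acyl bond and then the C8–H bond are cut, leading to ketone 31. Setting C8 on the ring is preferred to setting it on an open chain: around an acyclic C7 the two flanking carbons C6 and C11 are nearly equivalent, whereas the trans-lactone of 31 restricts the rotamers about C7–C8. The forward reduction must deliver hydride so that O8 ends cis to C11 and must leave the lactone alone. Because 33 can be reached from either C8 epimer (acylation with retention or esterification with inversion), this is the one centre that may be left to a conformational argument.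

**31 ⇒ 29 ⇒ 27.** The ketone is the hydrolysis product of dithiane 29, and the carbocycle is opened at C3=C4 by a retro-metathesis to 27. C3=C4 is the only ring bond that carries no stereocentre, and cutting it leaves two terminal olefins that are inert spectators in all earlier steps. Closing instead at C7–C8 or C8–C9 would load ring formation and stereocontrol onto one step. Precursor 27 has all carbons and C6, C7 and C10 in place. The forward reaction must close a ten-membered ring onto a 1,1-disubstituted olefin, which is the main uncertainty of the plan after the key step.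

**27 ⇒ 23 + 11 + 24.** Two bonds around C7 are cut, C7–C8 and C11–C13. This divides the skeleton into two eight-carbon pieces of similar size, butenolide 11 and dithiane 23, plus the C1 unit 24. An aldol or alkylation approach to C7–C8 would have to control C7 and C8 together. Here only C7 is created, under the reliable anti rule of a 5-substituted butenolide, and C8 is deferred at the ketone level. The forward step needs 1,4- rather than 1,2-addition, addition rather than deprotonation at C6, and capture of the enolate before it is protonated.

**11 ⇒ 9 ⇒ 7 ⇒ 6 ⇒ 2 + 3.** The C11=C7 double bond comes from sulfoxide elimination in 9. The C7–C11 bond comes from opening epoxide 7 with the two-carbon dianion of step 4. The C4–C5 bond comes from opening (R)-epichlorohydrin 3 with the alkenyl metal derived from 2 (from 1). C6 is bought from the chiral pool, which is safer than an asymmetric allylation. The order of the two openings decides the enantiomer: the alkenyl group must enter first at the oxirane CH2, so that the chlorine-bearing carbon becomes C7.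

**23 ⇒ 20 + 21, 20 ⇒ 19 ⇒ 18 ⇒ 17 ⇒ 15 ⇒ 12 + 13.** The C8–C9 bond is an alkylation of 1,3-dithiane 21 by iodide 20. C10 is made by auxiliary-controlled hydroxymethylation of imide 15 (C10–C14 bond), built from hex-5-enoic acid 12 and oxazolidinone 13. Desymmetrising a tris(hydroxymethyl)methane derivative was the obvious neighbour, but it needs an enantioselective differentiation of two like arms and more steps. The auxiliary route fixes C10 with a predictable sense in six steps and already carries the C1–C3 olefin arm.

## Roads not taken

**Alternative 1: ring contraction by a Wittig–Still rearrangement.** The cut is C7–C8, made together with the carbocycle. The thirteen-membered cyclic ether A1 (C8 bears SnBu3 and is linked through oxygen to C13; C7=C11 is a Z olefin) would undergo tin–lithium exchange with n-BuLi. The α-alkoxy organolithium would attack C7 in a [2,3]-shift as O–C13 breaks, giving cyclodecenol A2.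
- Merits: one step forms the ring by contraction of an easier larger ring, delivers C8 at the alcohol level with its configuration tied to C7 through a cyclic transition state, and creates the C11=C13 methylene directly. The endgame would be short.
- Weak points: A1 is itself demanding (a macrocyclic etherification with a stereodefined α-alkoxystannane, a Z-trisubstituted olefin and C6 and C10 along one linear chain). The [2,3]-shift competes with [1,2]-shift, and the sense of C7/C8 induction in so large a transition state cannot be predicted on paper.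
- Comparison: on C8 this road is better, since the chosen plan relies on a hydride reduction of 31 whose facial preference is not secure. The chosen plan sets against this its convergence, the dependable five-ring control of C7, and the fact that either C8 epimer can be brought to ester 33.

**Alternative 2: enone–cyclobutene photocycloaddition and thermal ring expansion.** The cuts are C9–C10 and C3–C4, followed by fragmentation of C4–C9 and C3–C10. Irradiation of enone A3 with cyclobutene ester A4 would give the tricyclic photoadduct A5. Heating would cleave the two cyclobutane bonds and expand the six-membered ring by four carbons, leaving olefins at C3=C4 and C9=C10.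
- Merits: no macrocyclisation is needed. The ten-membered ring is paid for by release of cyclobutane strain, and C6–O, C8=O, C14 and C15 are in place.
- Weak points: head-to-head regiochemistry at a β,β-disubstituted enone is doubtful. The C3=C4 geometry is dictated by the fragmentation, not by the target, and the 1,5-diene can undergo Cope rearrangement at the temperatures needed. Four of the five stereocentres of A5 are destroyed. C10 would have to come from a conjugate reduction in a medium ring, C7 from alkylation next to the C8 ketone with the whole C11–C13 unit, and C8 from a later reduction.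
- Comparison: in ring formation this road is better than the metathesis of 27, the least secure step of the chosen plan apart from the key step. The chosen plan sets against it that C6, C7 and C10 are fixed before the ring exists, by chiral pool, five-ring control and auxiliary, with a shorter endgame.

**Alternative 3: ketyl–acrylate macrocyclisation captured as a bridging lactone.** The cut is C8–C9. SmI2 (divalent samarium) with a proton source would reduce the C8 aldehyde of A6 to a ketyl that adds to C9 of the tethered acrylate. The C8 alkoxide would then acylate C14 to give the bridged lactone A7.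
- Merits: the ring, the C8 oxygen and the C10 centre arise together, and the bridging γ-lactone fixes the C8/C10 relationship from an achiral acrylate terminus. In this it is better than the chosen plan, which needs an auxiliary for C10 and a separate reduction for C8.
- Weak points: a ten-membered ketyl–olefin closure fights entropy and strain and competes with pinacol coupling and simple reduction. Aldehyde A6 is α-branched by a vinyl group and β-alkoxylated, so it is prone to epimerisation and β-elimination. After the key step the C14 lactone must be reopened, O8 and O14 distinguished, both PMB ethers removed and C12 oxidised to the lactone, which makes a long endgame.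
- Comparison: both roads close a medium ring in a step of uncertain efficiency, so neither wins there. The chosen plan sets against the combined C8/C10 control of this road its stable intermediates (no enolisable β,γ-unsaturated aldehyde) and a six-step endgame in which the sensitive methylene is unmasked only at the end.

Key step: step 12

Remark on the chemistry: the C3=C4 olefin is read as having C2 and C5 on the same side of the ring (ring-cis), which is E in CIP terms because C15 outranks C5; germacrane numbering is used for all ring compounds and the SMILES strings are authoritative.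

## Route

Step 1
Reactants: 1 2-bromoprop-2-en-1-ol
Product: 2 [(2-bromoprop-2-en-1-yl)oxy](tert-butyl)dimethylsilane
Conditions: TBSCl, imidazole, CH2Cl2, 0 °C to rt
Reagents that add atoms: tert-butyldimethylsilyl chloride, CC(C)(C)[Si](C)(C)Cl
Why: Routine silylation of a primary allylic alcohol; it installs the group that protects O15 to the end.

Step 2
Reactants: 2 [(2-bromoprop-2-en-1-yl)oxy](tert-butyl)dimethylsilane, 3 (R)-epichlorohydrin
Product: 6 (2R)-4-{[(tert-butyldimethylsilyl)oxy]methyl}-1-chloropent-4-en-2-ol, via alkenyllithium 4 (not isolated), via alkenylmagnesium bromide 5 (not isolated)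
Conditions: t-BuLi (2.0 equiv), Et2O, −78 °C; MgBr2·OEt2, −78 °C; CuI (10 mol%), 3, −78 to −30 °C; aq. NH4Cl
Reagents that add atoms: none
Why: Bromine–lithium exchange at −78 °C and immediate transmetalation give an alkenyl Grignard reagent, which under copper catalysis opens the oxirane of 3 at its unsubstituted carbon (SN2) without touching the C–Cl bond; kept cold in ether, the alkenyllithium should have no time for O-to-C silyl migration. The stereocentre of 3 is not a reaction site and is carried over unchanged.

Step 3
Reactants: 6 (2R)-4-{[(tert-butyldimethylsilyl)oxy]methyl}-1-chloropent-4-en-2-ol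
Product: 7 (2R)-2-(2-{[(tert-butyldimethylsilyl)oxy]methyl}prop-2-en-1-yl)oxirane
Conditions: K2CO3, MeOH, 0 °C to rt
Reagents that add atoms: none
Why: Intramolecular Williamson etherification of the chlorohydrin; the C–O bond at the stereocentre is not broken, so the configuration is retained and the former CH2Cl becomes the electrophilic carbon for C7.

Step 4
Reactants: 7 (2R)-2-(2-{[(tert-butyldimethylsilyl)oxy]methyl}prop-2-en-1-yl)oxirane
Product: 9 (5R)-5-(2-{[(tert-butyldimethylsilyl)oxy]methyl}prop-2-en-1-yl)-3-(phenylsulfanyl)oxolan-2-one (both C3 epimers), via hydroxy acid 8 (not isolated)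
Conditions: PhSCH2CO2H, LiN(i-Pr)2 (2.1 equiv), THF, −78 to 0 °C; 7, 0 °C to rt; cold 1 M HCl; pyridinium tosylate (cat.), toluene, 60 °C
Reagents that add atoms: (phenylsulfanyl)acetic acid, OC(=O)CSc1ccccc1
Why: The dilithio dianion of the sulfenylated acetic acid opens the terminal epoxide at CH2 (SN2, the future C7–C11 bond), and the γ-hydroxy acid lactonises under mild acid; the carbinol carbon C6 is untouched. The sulfur-bearing carbon forms as a mixture, which is irrelevant because it becomes sp2 in step 5.

Step 5
Reactants: 9 (5R)-5-(2-{[(tert-butyldimethylsilyl)oxy]methyl}prop-2-en-1-yl)-3-(phenylsulfanyl)oxolan-2-one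
Product: 11 (5R)-5-(2-{[(tert-butyldimethylsilyl)oxy]methyl}prop-2-en-1-yl)furan-2(5H)-one, via sulfoxide 10 (not isolated)
Conditions: mCPBA (1.0 equiv), CH2Cl2, −78 °C; NaHCO3 wash, solvent exchange; toluene, 110 °C
Reagents that add atoms: none
Why: Oxidation of the sulfide is far faster than epoxidation of the 1,1-disubstituted olefin at −78 °C, and the α-sulfinyl lactone then undergoes thermal syn-elimination toward C7, the only β-hydrogens, to give the butenolide (sulfoxide pyrolysis). The neutral conditions leave the base-sensitive C6–H alone.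

Step 6
Reactants: 12 hex-5-enoic acid, 13 (4R)-4-benzyl-1,3-oxazolidin-2-one
Product: 15 (4R)-4-benzyl-3-(hex-5-enoyl)-1,3-oxazolidin-2-one, via mixed anhydride 14 (not isolated)
Conditions: PivCl, Et3N, THF, −20 °C; then LiCl, 13, −20 °C to rt
Reagents that add atoms: none
Why: N-Acylation of the oxazolidinone through the mixed pivalic anhydride under LiCl/Et3N activation, the standard entry to the auxiliary-bearing imide; no stereocentre is formed.

Step 7
Reactants: 15 (4R)-4-benzyl-3-(hex-5-enoyl)-1,3-oxazolidin-2-one
Product: 17 (4R)-4-benzyl-3-[(2S)-2-(hydroxymethyl)hex-5-enoyl]-1,3-oxazolidin-2-one, via titanium enolate 16 (not isolated)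
Conditions: TiCl4 (1.05 equiv), i-Pr2NEt (1.1 equiv), CH2Cl2, 0 °C; 1,3,5-trioxane (1.2 equiv), TiCl4 (1.05 equiv), 0 °C
Reagents that add atoms: 1,3,5-trioxane, C1OCOCO1
Why: Soft enolisation gives the chelated chlorotitanium Z-enolate, whose face syn to the benzyl group is blocked, so the TiCl4-activated formaldehyde equivalent adds anti to it (auxiliary-controlled hydroxymethylation, a variant of the Evans alkylation). With the (R)-auxiliary this gives the (2S)-imide, which is C10 with the configuration required in 36.

Step 8
Reactants: 17 (4R)-4-benzyl-3-[(2S)-2-(hydroxymethyl)hex-5-enoyl]-1,3-oxazolidin-2-one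
Product: 18 (4R)-4-benzyl-3-[(2S)-2-({[tert-butyl(dimethyl)silyl]oxy}methyl)hex-5-enoyl]-1,3-oxazolidin-2-one
Conditions: TBSCl, imidazole, DMF, rt
Reagents that add atoms: tert-butyldimethylsilyl chloride, CC(C)(C)[Si](C)(C)Cl
Why: Routine silylation of the primary alcohol; imidazole is too weak a base to epimerise the imide α-centre.

Step 9
Reactants: 18 (4R)-4-benzyl-3-[(2S)-2-({[tert-butyl(dimethyl)silyl]oxy}methyl)hex-5-enoyl]-1,3-oxazolidin-2-one
Product: 19 (2R)-2-({[tert-butyl(dimethyl)silyl]oxy}methyl)hex-5-en-1-ol
Conditions: LiBH4, MeOH (1 equiv), Et2O, 0 °C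
Reagents that add atoms: none
Why: LiBH4 reduces the exocyclic imide carbonyl to the primary alcohol and releases the auxiliary for recovery; no enolisable carbonyl remains, so C10 is configurationally safe, and under these cold conditions the silyl group should not migrate to the new hydroxyl.

Step 10
Reactants: 19 (2R)-2-({[tert-butyl(dimethyl)silyl]oxy}methyl)hex-5-en-1-ol
Product: 20 tert-butyl{[(2S)-2-(iodomethyl)hex-5-en-1-yl]oxy}dimethylsilane
Conditions: I2, PPh3, imidazole, CH2Cl2, 0 °C to rt
Reagents that add atoms: iodine, II
Why: Appel-type iodination of the primary alcohol through the alkoxyphosphonium ion; substitution occurs at CH2 and not at C10 (the descriptor changes only because iodine outranks oxygen).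

Step 11
Reactants: 20 tert-butyl{[(2S)-2-(iodomethyl)hex-5-en-1-yl]oxy}dimethylsilane, 21 1,3-dithiane
Product: 23 tert-butyl{[(2R)-2-(1,3-dithian-2-ylmethyl)hex-5-en-1-yl]oxy}dimethylsilane, via 2-lithio-1,3-dithiane 22 (not isolated)
Conditions: 21 (1.3 equiv), n-BuLi, THF, −30 °C; then 20, −78 to 0 °C
Reagents that add atoms: none
Why: Corey–Seebach alkylation: 2-lithio-1,3-dithiane displaces the primary iodide (SN2) and forms the C8–C9 bond; a slight excess of the anion suppresses double alkylation.

Step 12
Reactants: 23 tert-butyl{[(2R)-2-(1,3-dithian-2-ylmethyl)hex-5-en-1-yl]oxy}dimethylsilane, 11 (5R)-5-(2-{[(tert-butyldimethylsilyl)oxy]methyl}prop-2-en-1-yl)furan-2(5H)-one, 24 Eschenmoser's salt (N,N-dimethylmethaniminium iodide)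
Product: 27 (3R,4S,5R)-5-[2-({[tert-butyl(dimethyl)silyl]oxy}methyl)prop-2-en-1-yl]-4-{2-[(2R)-2-({[tert-butyl(dimethyl)silyl]oxy}methyl)hex-5-en-1-yl]-1,3-dithian-2-yl}-3-[(dimethylamino)methyl]oxolan-2-one, via lithiated dithiane 25 (not isolated), via lithium enolate 26 (not isolated)
Conditions: 23, n-BuLi (1.0 equiv), THF, −20 °C; DMPU (4 equiv), −78 °C; 11 (1.05 equiv, slow addition), −78 °C; 24 (2.5 equiv), −78 to 0 °C
Reagents that add atoms: none
Why: n-BuLi deprotonates C8 of 23 to the sulfur-stabilised carbanion 25; in THF/DMPU this soft, solvent-separated anion adds to C7 of butenolide 11 in a conjugate (Michael) sense, and the lactone lithium enolate 26 is captured at C11 by the iminium ion of 24 (Mannich reaction), so that C7–C8 and C11–C13 are made in one flask. The closest known reaction type is the tandem conjugate addition of 2-lithio-1,3-dithianes to 2(5H)-furanones with in situ trapping of the enolate by carbon electrophiles, joined to the familiar aminomethylation of lactone enolates with Eschenmoser's salt. No ring is closed. C7 is set by the C6 substituent: on the nearly planar five-membered ring the nucleophile enters anti to the C5 arm, giving the trans C6/C7 lactone (4S,5R). C11 is set by the new C7 substituent: the iminium ion approaches the enolate face anti to the bulky dithianyl group (3R), and this centre is erased in step 17, so it needs no fidelity. The step needs 1,4- rather than 1,2-addition and addition rather than deprotonation at C6; the polar cosolvent and the charge-delocalised anion secure the first, and low temperature with slow addition of 11 to the anion should limit the second. The silyl ethers and both terminal olefins are inert, and C6 and C10 are not touched.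

Step 13
Reactants: 27 (3R,4S,5R)-5-[2-({[tert-butyl(dimethyl)silyl]oxy}methyl)prop-2-en-1-yl]-4-{2-[(2R)-2-({[tert-butyl(dimethyl)silyl]oxy}methyl)hex-5-en-1-yl]-1,3-dithian-2-yl}-3-[(dimethylamino)methyl]oxolan-2-one
Product: 29 (3E,6R,7S,10R,11R)-14,15-bis[(tert-butyldimethylsilyl)oxy]-13-(dimethylamino)-8,8-(propane-1,3-diyldisulfanediyl)germacr-3-en-12,6-olide, via ammonium tosylate 28 (not isolated)
Conditions: TsOH·H2O (1.0 equiv), CH2Cl2, rt; second-generation Grubbs catalyst (H2IMes)(PCy3)Cl2Ru=CHPh (2 × 10 mol%), toluene (1 mM), 80 °C, argon sparge; aq. NaHCO3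
Reagents that add atoms: none
Why: Ring-closing olefin metathesis: the ruthenium carbene forms at the monosubstituted C3 olefin and closes onto the 1,1-disubstituted C4 methylene with loss of ethene; protonation keeps nitrogen off the metal and keeps C11–C13 masked, so that no electron-poor methylene can compete for an eight-membered ring. The fully substituted C8 and the trans-lactone bring the chain ends together, and because metathesis is reversible the ring should settle on the less strained ring-cis trisubstituted olefin (3E).

Step 14
Reactants: 29 (3E,6R,7S,10R,11R)-14,15-bis[(tert-butyldimethylsilyl)oxy]-13-(dimethylamino)-8,8-(propane-1,3-diyldisulfanediyl)germacr-3-en-12,6-olide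
Product: 31 (3E,6R,7S,10R,11R)-14,15-bis[(tert-butyldimethylsilyl)oxy]-13-(dimethylamino)-8-oxogermacr-3-en-12,6-olide, via ammonium trifluoroacetate 30 (not isolated)
Conditions: TFA (1.05 equiv), MeCN/H2O (9:1), 0 °C; PhI(OCOCF3)2 (1.3 equiv), 0 °C, 10 min; aq. NaHCO3
Reagents that add atoms: water, O
Why: The trivalent iodine reagent oxidises sulfur and water hydrolyses the resulting sulfonium ion to the ketone (oxidative dethioacetalisation); protonation protects nitrogen from oxidation, and the isolated olefin and silyl ethers should tolerate the short, cold, mildly acidic treatment. The β-acyloxy ketone is liberated under acid, where neither C7 epimerisation nor β-elimination of the C6 carboxylate is expected, and it is reduced without storage.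

Step 15
Reactants: 31 (3E,6R,7S,10R,11R)-14,15-bis[(tert-butyldimethylsilyl)oxy]-13-(dimethylamino)-8-oxogermacr-3-en-12,6-olide
Product: 32 (3E,6R,7R,8R,10R,11R)-14,15-bis[(tert-butyldimethylsilyl)oxy]-13-(dimethylamino)-8-hydroxygermacr-3-en-12,6-olide
Conditions: LiAlH(Ot-Bu)3 (3 equiv), THF, −78 to −40 °C; aq. NH4Cl at −40 °C
Reagents that add atoms: none
Why: The bulky alkoxyaluminium hydride reduces the ketone and leaves the lactone alone, and the amine adduct keeps C11–C13 out of reach of conjugate reduction. The trans-lactone holds C5–C6–C7–C8 near antiperiplanar, so the ten-membered ring needs a gauche C6–C7–C8–C9 torsion, and the rotamer with C9 beside H7 and not beside C11 turns the carbonyl oxygen toward the C11 face. Hydride entering from the ring periphery, anti to C6, should then give O8 cis to C11, which is 8R; the cold quench avoids translactonisation of the alkoxide.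

Step 16
Reactants: 32 (3E,6R,7R,8R,10R,11R)-14,15-bis[(tert-butyldimethylsilyl)oxy]-13-(dimethylamino)-8-hydroxygermacr-3-en-12,6-olide
Product: 33 (3E,6R,7R,8R,10R,11R)-14,15-bis[(tert-butyldimethylsilyl)oxy]-13-(dimethylamino)-8-(methacryloyloxy)germacr-3-en-12,6-olide
Conditions: methacrylic anhydride (3 equiv), Et3N, DMAP (0.2 equiv), CH2Cl2, 0 °C to rt
Reagents that add atoms: methacrylic anhydride, CC(=C)C(=O)OC(=O)C(C)=C
Why: DMAP-catalysed acylation of the secondary alcohol with retention at C8; the tertiary amine is inert, and capping O8 also removes the risk of translactonisation onto C12.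

Step 17
Reactants: 33 (3E,6R,7R,8R,10R,11R)-14,15-bis[(tert-butyldimethylsilyl)oxy]-13-(dimethylamino)-8-(methacryloyloxy)germacr-3-en-12,6-olide
Product: 35 (3E,6R,7R,8R,10R)-14,15-bis[(tert-butyldimethylsilyl)oxy]-8-(methacryloyloxy)germacra-3,11(13)-dien-12,6-olide, via trimethylammonium iodide 34 (not isolated)
Conditions: MeI (5 equiv), THF, rt; then sat. aq. NaHCO3, EtOAc, rt
Reagents that add atoms: none
Why: Exhaustive methylation turns the dimethylamino group into a leaving group, and bicarbonate then triggers E1cB (Hofmann-type) elimination across C11–C13 of the β-ammonium lactone. The conditions are mild enough for the methacrylate and the silyl ethers, and the C11 stereocentre is erased as planned.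

Step 18
Reactants: 35 (3E,6R,7R,8R,10R)-14,15-bis[(tert-butyldimethylsilyl)oxy]-8-(methacryloyloxy)germacra-3,11(13)-dien-12,6-olide
Product: 36 (3E,6R,7R,8R,10R)-14,15-dihydroxy-8-(methacryloyloxy)germacra-3,11(13)-dien-12,6-olide (CNP0303865.1)
Conditions: HF·pyridine, pyridine/THF, 0 °C to rt
Reagents that add atoms: none
Why: Buffered fluoride cleaves both primary silyl ethers; the medium is neither basic nor nucleophilic enough to add to the two enoates or to move the acyl group.

## Compound list

1 | 2-bromoprop-2-en-1-ol | OCC(Br)=C | starting material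
2 | [(2-bromoprop-2-en-1-yl)oxy](tert-butyl)dimethylsilane | C=C(Br)CO[Si](C)(C)C(C)(C)C | intermediate
3 | (R)-epichlorohydrin, (2R)-2-(chloromethyl)oxirane | ClC[C@H]1CO1 | starting material
4 | {3-[(tert-butyldimethylsilyl)oxy]prop-1-en-2-yl}lithium | [Li]C(=C)CO[Si](C)(C)C(C)(C)C | intermediate (not isolated)
5 | {3-[(tert-butyldimethylsilyl)oxy]prop-1-en-2-yl}magnesium bromide | Br[Mg]C(=C)CO[Si](C)(C)C(C)(C)C | intermediate (not isolated)
6 | (2R)-4-{[(tert-butyldimethylsilyl)oxy]methyl}-1-chloropent-4-en-2-ol | ClC[C@H](O)CC(=C)CO[Si](C)(C)C(C)(C)C | intermediate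
7 | (2R)-2-(2-{[(tert-butyldimethylsilyl)oxy]methyl}prop-2-en-1-yl)oxirane | C=C(CO[Si](C)(C)C(C)(C)C)C[C@@H]1CO1 | intermediate
8 | (4R)-6-{[(tert-butyldimethylsilyl)oxy]methyl}-4-hydroxy-2-(phenylsulfanyl)hept-6-enoic acid (C2 epimers) | OC(=O)C(Sc1ccccc1)C[C@H](O)CC(=C)CO[Si](C)(C)C(C)(C)C | intermediate (not isolated)
9 | (5R)-5-(2-{[(tert-butyldimethylsilyl)oxy]methyl}prop-2-en-1-yl)-3-(phenylsulfanyl)oxolan-2-one (C3 epimers) | O=C1C(Sc2ccccc2)C[C@H](O1)CC(=C)CO[Si](C)(C)C(C)(C)C | intermediate
10 | (5R)-5-(2-{[(tert-butyldimethylsilyl)oxy]methyl}prop-2-en-1-yl)-3-(phenylsulfinyl)oxolan-2-one | O=C1C(S(=O)c2ccccc2)C[C@H](O1)CC(=C)CO[Si](C)(C)C(C)(C)C | intermediate (not isolated)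
11 | (5R)-5-(2-{[(tert-butyldimethylsilyl)oxy]methyl}prop-2-en-1-yl)furan-2(5H)-one | O=C1C=C[C@H](O1)CC(=C)CO[Si](C)(C)C(C)(C)C | intermediate (key-step precursor)
12 | hex-5-enoic acid | C=CCCCC(=O)O | starting material
13 | (4R)-4-benzyl-1,3-oxazolidin-2-one | O=C1N[C@H](Cc2ccccc2)CO1 | starting material
14 | hex-5-enoic pivalic anhydride | C=CCCCC(=O)OC(=O)C(C)(C)C | intermediate (not isolated)
15 | (4R)-4-benzyl-3-(hex-5-enoyl)-1,3-oxazolidin-2-one | C=CCCCC(=O)N1[C@H](Cc2ccccc2)COC1=O | intermediate
16 | trichlorotitanium (Z)-enolate of 15 | C=CCC/C=C(\O[Ti](Cl)(Cl)Cl)N1[C@H](Cc2ccccc2)COC1=O | intermediate (not isolated)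
17 | (4R)-4-benzyl-3-[(2S)-2-(hydroxymethyl)hex-5-enoyl]-1,3-oxazolidin-2-one | C=CCC[C@@H](CO)C(=O)N1[C@H](Cc2ccccc2)COC1=O | intermediate
18 | (4R)-4-benzyl-3-[(2S)-2-({[tert-butyl(dimethyl)silyl]oxy}methyl)hex-5-enoyl]-1,3-oxazolidin-2-one | C=CCC[C@@H](CO[Si](C)(C)C(C)(C)C)C(=O)N1[C@H](Cc2ccccc2)COC1=O | intermediate
19 | (2R)-2-({[tert-butyl(dimethyl)silyl]oxy}methyl)hex-5-en-1-ol | C=CCC[C@@H](CO[Si](C)(C)C(C)(C)C)CO | intermediate
20 | tert-butyl{[(2S)-2-(iodomethyl)hex-5-en-1-yl]oxy}dimethylsilane | C=CCC[C@@H](CO[Si](C)(C)C(C)(C)C)CI | intermediate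
21 | 1,3-dithiane | C1CSCSC1 | starting material
22 | 2-lithio-1,3-dithiane | [Li]C1SCCCS1 | intermediate (not isolated)
23 | tert-butyl{[(2R)-2-(1,3-dithian-2-ylmethyl)hex-5-en-1-yl]oxy}dimethylsilane | C=CCC[C@@H](CO[Si](C)(C)C(C)(C)C)CC1SCCCS1 | intermediate (key-step precursor)
24 | Eschenmoser's salt, N,N-dimethylmethaniminium iodide | C=[N+](C)C.[I-] | starting material
25 | {2-[(2R)-2-({[tert-butyl(dimethyl)silyl]oxy}methyl)hex-5-en-1-yl]-1,3-dithian-2-yl}lithium | C=CCC[C@@H](CO[Si](C)(C)C(C)(C)C)CC1([Li])SCCCS1 | intermediate (not isolated)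
26 | lithium enolate of the trans-4,5-disubstituted lactone (C7–C8 formed, C11 enolate) | [Li]OC1=C[C@H](C2(C[C@H](CO[Si](C)(C)C(C)(C)C)CCC=C)SCCCS2)[C@@H](CC(=C)CO[Si](C)(C)C(C)(C)C)O1 | intermediate (not isolated)
27 | (3R,4S,5R)-5-[2-({[tert-butyl(dimethyl)silyl]oxy}methyl)prop-2-en-1-yl]-4-{2-[(2R)-2-({[tert-butyl(dimethyl)silyl]oxy}methyl)hex-5-en-1-yl]-1,3-dithian-2-yl}-3-[(dimethylamino)methyl]oxolan-2-one | CN(C)C[C@@H]1C(=O)O[C@H](CC(=C)CO[Si](C)(C)C(C)(C)C)[C@H]1C1(C[C@H](CO[Si](C)(C)C(C)(C)C)CCC=C)SCCCS1 | intermediate (key-step product)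
28 | dimethylammonium 4-methylbenzenesulfonate of 27 | C[NH+](C)C[C@@H]1C(=O)O[C@H](CC(=C)CO[Si](C)(C)C(C)(C)C)[C@H]1C1(C[C@H](CO[Si](C)(C)C(C)(C)C)CCC=C)SCCCS1.Cc1ccc(S(=O)(=O)[O-])cc1 | intermediate (not isolated)
29 | (3E,6R,7S,10R,11R)-14,15-bis[(tert-butyldimethylsilyl)oxy]-13-(dimethylamino)-8,8-(propane-1,3-diyldisulfanediyl)germacr-3-en-12,6-olide | CN(C)C[C@@H]1C(=O)O[C@@H]2C/C(CO[Si](C)(C)C(C)(C)C)=C\CC[C@@H](CO[Si](C)(C)C(C)(C)C)CC3(SCCCS3)[C@@H]12 | intermediate
30 | dimethylammonium trifluoroacetate of 29 | C[NH+](C)C[C@@H]1C(=O)O[C@@H]2C/C(CO[Si](C)(C)C(C)(C)C)=C\CC[C@@H](CO[Si](C)(C)C(C)(C)C)CC3(SCCCS3)[C@@H]12.[O-]C(=O)C(F)(F)F | intermediate (not isolated)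
31 | (3E,6R,7S,10R,11R)-14,15-bis[(tert-butyldimethylsilyl)oxy]-13-(dimethylamino)-8-oxogermacr-3-en-12,6-olide | CN(C)C[C@@H]1C(=O)O[C@@H]2C/C(CO[Si](C)(C)C(C)(C)C)=C\CC[C@@H](CO[Si](C)(C)C(C)(C)C)CC(=O)[C@@H]12 | intermediate
32 | (3E,6R,7R,8R,10R,11R)-14,15-bis[(tert-butyldimethylsilyl)oxy]-13-(dimethylamino)-8-hydroxygermacr-3-en-12,6-olide | CN(C)C[C@@H]1C(=O)O[C@@H]2C/C(CO[Si](C)(C)C(C)(C)C)=C\CC[C@@H](CO[Si](C)(C)C(C)(C)C)C[C@@H](O)[C@@H]12 | intermediate
33 | (3E,6R,7R,8R,10R,11R)-14,15-bis[(tert-butyldimethylsilyl)oxy]-13-(dimethylamino)-8-(methacryloyloxy)germacr-3-en-12,6-olide | CN(C)C[C@@H]1C(=O)O[C@@H]2C/C(CO[Si](C)(C)C(C)(C)C)=C\CC[C@@H](CO[Si](C)(C)C(C)(C)C)C[C@@H](OC(=O)C(C)=C)[C@@H]12 | intermediate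
34 | trimethylammonium iodide of 33 | C[N+](C)(C)C[C@@H]1C(=O)O[C@@H]2C/C(CO[Si](C)(C)C(C)(C)C)=C\CC[C@@H](CO[Si](C)(C)C(C)(C)C)C[C@@H](OC(=O)C(C)=C)[C@@H]12.[I-] | intermediate (not isolated)
35 | (3E,6R,7R,8R,10R)-14,15-bis[(tert-butyldimethylsilyl)oxy]-8-(methacryloyloxy)germacra-3,11(13)-dien-12,6-olide | C=C1C(=O)O[C@@H]2C/C(CO[Si](C)(C)C(C)(C)C)=C\CC[C@@H](CO[Si](C)(C)C(C)(C)C)C[C@@H](OC(=O)C(C)=C)[C@@H]12 | intermediate
36 | (3E,6R,7R,8R,10R)-14,15-dihydroxy-8-(methacryloyloxy)germacra-3,11(13)-dien-12,6-olide (CNP0303865.1) | C=C(C)C(=O)O[C@@H]1C[C@H](CO)CC/C=C(/CO)C[C@H]2OC(=O)C(=C)[C@H]12 | target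

## Step count and least certain steps

Total: 18 steps. Longest linear sequence: 13 steps (12 to 36 through steps 6–18); the butenolide branch (steps 1–5) joins at step 12.

**Step 12 (key step).** The most likely failure is proton transfer in place of addition. The strongly basic 2-alkyl-dithianyl anion can remove the acidic C6–H of 11, which consumes both partners and erodes C6. A second risk is incomplete capture of enolate 26 by the sparingly soluble iminium salt, with proton return or double aminomethylation. The fallback sets out from 23 and 11 and comes back at 27; it separates the two bond formations. Anion 25 is generated as before, 11 is added slowly at −78 °C and the enolate is quenched cold with acetic acid to give the C11-unsubstituted trans lactone (4S,5R)-5-[2-({[tert-butyl(dimethyl)silyl]oxy}methyl)prop-2-en-1-yl]-4-{2-[(2R)-2-({[tert-butyl(dimethyl)silyl]oxy}methyl)hex-5-en-1-yl]-1,3-dithian-2-yl}oxolan-2-one F1, which is purified. F1 is then deprotonated with LiN(i-Pr)2 in THF at −78 °C, where no carbanion or alkyllithium is left, to regenerate enolate 26, which is aminomethylated with 24 to return to 27.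

**Step 13.** The most likely failure is oligomerisation through the monosubstituted olefin, because closure onto the 1,1-disubstituted olefin is slowed by medium-ring strain and the thioacetal sulfurs can tie up the ruthenium carbene. The fallback sets out from 27 and comes back at 31; it removes sulfur before the ring is closed. Compound 27 is protonated with TFA to the ammonium trifluoroacetate F2, and the dithiane is hydrolysed with PhI(OCOCF3)2 in aqueous MeCN to the acyclic C8 ketone (3R,4S,5R)-5-[2-({[tert-butyl(dimethyl)silyl]oxy}methyl)prop-2-en-1-yl]-4-[(3R)-3-({[tert-butyl(dimethyl)silyl]oxy}methyl)hept-6-enoyl]-3-[(dimethylamino)methyl]oxolan-2-one F3. Its ammonium tosylate F4 is cyclised with the same ruthenium catalyst at high dilution; the sp2 C8 changes the torsional demands of the ring and no sulfur competes for the metal. Neutralisation gives 31 directly, so step 14 is no longer needed. This fallback cures catalyst sequestration but not ring strain itself.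

**Step 15.** The most likely failure is poor or reversed facial selectivity, because the preference rests on a conformational argument for a ten-membered ring and not on a reagent. The fallback sets out from 31 and comes back at 33. If the reduction (with LiAlH(Ot-Bu)3 or with NaBH4/CeCl3 in MeOH at −78 °C) gives mainly the epimeric alcohol (3E,6R,7R,8S,10R,11R)-14,15-bis[(tert-butyldimethylsilyl)oxy]-13-(dimethylamino)-8-hydroxygermacr-3-en-12,6-olide F5, this is esterified under Mitsunobu conditions (methacrylic acid, PPh3, diisopropyl azodicarboxylate, toluene, 0 °C). Substitution with inversion at C8 gives 33. Both epimers therefore reach 33, one by acylation with retention (step 16) and the other by inversion.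

**Step 2.** The most likely failure is degradation of the alkenyl metal before the C–C bond is formed, by O-to-C silyl migration or by β-elimination of silanolate to an allene. The fallback sets out from 1 and 3 and comes back at 6; it keeps silicon out of the metallation. Alcohol 1 is treated with n-BuLi (1 equiv) and then t-BuLi (2 equiv) in ether to give the O,C-dilithio species lithium 2-lithioprop-2-en-1-olate F6, whose alkoxide can neither migrate nor leave. After transmetalation with MgBr2·OEt2 and addition of CuI (cat.), it opens 3 to give (4R)-5-chloro-2-methylidenepentane-1,4-diol F7. Selective silylation of the primary allylic hydroxyl (TBSCl, imidazole, CH2Cl2, −20 °C) returns to 6.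

## Further compounds

F1 | step 12 | (4S,5R)-5-[2-({[tert-butyl(dimethyl)silyl]oxy}methyl)prop-2-en-1-yl]-4-{2-[(2R)-2-({[tert-butyl(dimethyl)silyl]oxy}methyl)hex-5-en-1-yl]-1,3-dithian-2-yl}oxolan-2-one | O=C1C[C@H](C2(C[C@H](CO[Si](C)(C)C(C)(C)C)CCC=C)SCCCS2)[C@@H](CC(=C)CO[Si](C)(C)C(C)(C)C)O1
F2 | step 13 | dimethylammonium trifluoroacetate of 27 | C[NH+](C)C[C@@H]1C(=O)O[C@H](CC(=C)CO[Si](C)(C)C(C)(C)C)[C@H]1C1(C[C@H](CO[Si](C)(C)C(C)(C)C)CCC=C)SCCCS1.[O-]C(=O)C(F)(F)F
F3 | step 13 | (3R,4S,5R)-5-[2-({[tert-butyl(dimethyl)silyl]oxy}methyl)prop-2-en-1-yl]-4-[(3R)-3-({[tert-butyl(dimethyl)silyl]oxy}methyl)hept-6-enoyl]-3-[(dimethylamino)methyl]oxolan-2-one | CN(C)C[C@@H]1C(=O)O[C@H](CC(=C)CO[Si](C)(C)C(C)(C)C)[C@H]1C(=O)C[C@H](CO[Si](C)(C)C(C)(C)C)CCC=C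
F4 | step 13 | dimethylammonium 4-methylbenzenesulfonate of F3 | C[NH+](C)C[C@@H]1C(=O)O[C@H](CC(=C)CO[Si](C)(C)C(C)(C)C)[C@H]1C(=O)C[C@H](CO[Si](C)(C)C(C)(C)C)CCC=C.Cc1ccc(S(=O)(=O)[O-])cc1
F5 | step 15 | (3E,6R,7R,8S,10R,11R)-14,15-bis[(tert-butyldimethylsilyl)oxy]-13-(dimethylamino)-8-hydroxygermacr-3-en-12,6-olide | CN(C)C[C@@H]1C(=O)O[C@@H]2C/C(CO[Si](C)(C)C(C)(C)C)=C\CC[C@@H](CO[Si](C)(C)C(C)(C)C)C[C@H](O)[C@@H]12
F6 | step 2 | lithium 2-lithioprop-2-en-1-olate | [Li]OCC([Li])=C
F7 | step 2 | (4R)-5-chloro-2-methylidenepentane-1,4-diol | ClC[C@H](O)CC(=C)CO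
A1 | alternative 1 | thirteen-membered cyclic allyl α-(tributylstannyl) ether (O links C8 and C13; Z-C7=C11; O6 and O12 as PMB ethers; O14 and O15 as TBS ethers) | CCCC[Sn](CCCC)(CCCC)[C@@H]1C[C@H](CO[Si](C)(C)C(C)(C)C)CC/C=C(/CO[Si](C)(C)C(C)(C)C)C[C@@H](OCc2ccc(OC)cc2)/C=C(/COCc2ccc(OC)cc2)CO1
A2 | alternative 1 | cyclodecenol with free C8–OH, C7 bearing the C11=C13 methylene and C12 PMB ether, C6 PMB ether | O[C@@H]1C[C@H](CO[Si](C)(C)C(C)(C)C)CC/C=C(/CO[Si](C)(C)C(C)(C)C)C[C@@H](OCc2ccc(OC)cc2)[C@@H]1C(=C)COCc1ccc(OC)cc1
A3 | alternative 2 | (5R)-3-({[tert-butyl(dimethyl)silyl]oxy}methyl)-5-[(triethylsilyl)oxy]cyclohex-2-en-1-one | O=C1C[C@H](O[Si](CC)(CC)CC)CC(CO[Si](C)(C)C(C)(C)C)=C1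
A4 | alternative 2 | methyl cyclobut-1-ene-1-carboxylate | COC(=O)C1=CCC1
A5 | alternative 2 | cis-anti-cis tricyclic photoadduct containing a bicyclo[2.2.0]hexane | O=C1C[C@H](O[Si](CC)(CC)CC)C[C@]2(CO[Si](C)(C)C(C)(C)C)[C@H]1[C@@]1(C(=O)OC)CC[C@@H]21
A6 | alternative 3 | acyclic C8 aldehyde tethered to the C9=C10 methyl acrylate (C6 and C12 PMB ethers, C15 TBS ether) | O=C[C@@H](C(=C)COCc1ccc(OC)cc1)[C@H](OCc1ccc(OC)cc1)C/C(CO[Si](C)(C)C(C)(C)C)=C\CCC(=C)C(=O)OC
A7 | alternative 3 | ten-membered ring bridged by the C8–O–C14 γ-lactone | O=C1O[C@@H]2C[C@H]1CC/C=C(/CO[Si](C)(C)C(C)(C)C)C[C@@H](OCc3ccc(OC)cc3)[C@@H]2C(=C)COCc2ccc(OC)cc2
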